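**Retrosynthetic overview**

1. Rings: A = 3,5-dihydroxyphenoxy ring; B = central ring (B1–O–A, B2–OH, B4–OH, B6–O–C); C = biaryl ring bound through the oxygen on C1 to B6 and through C5 to ring D (2,4,6-trihydroxyphenyl).
2. Feature carrying the strategy: the oxygens on B1, B2, B4 and B6 of ring B have four different roles, so ring B is built from a cyclobutenone: a Moore benzannulation closes the B3–B4 bond and delivers them as OMOM (B1), OEt (B2), free OH (B4) and OiPr (B6).
3. Disconnections, last to first: global O-dealkylation; C4–OH from a formyl group (Baeyer–Villiger); B6–O–C1 by SNAr on a rings C–D fluoroaldehyde (C5–D bond by Suzuki–Miyaura coupling); B1–O–A by aryne O-arylation.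
4. Cyclobutenone precursor: isopropyl semisquarate (from diisopropyl squarate) plus 1-ethoxyvinyllithium, then MOM capping of the carbinol.
5. Ring order: only ring B is formed in the route (step 4); rings A, C and D enter as intact arenes, ring A first, then the C–D unit.

Key step: step 4

Remark: the target is achiral; the three cyclobutenone intermediates that carry one stereocentre are handled as racemates, and that centre is erased by step 4 at the latest.

**Route**

Step 1
Reactants: 1 diisopropyl squarate
Product: 3 3-(propan-2-yloxy)cyclobut-3-ene-1,2-dione (isopropyl semisquarate), via hydroxycyclobutenone 2 (not isolated)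
Conditions: LiAlH(OtBu)3, THF, −20 °C; then conc. aq HCl, CH2Cl2, rt
Reagents that add atoms: water (from the aqueous HCl), O
Why: Mono 1,2-reduction of one squarate carbonyl by the bulky hydride gives allylic alcohol 2, and its acid-promoted ionisation, capture of water at the alkoxy-bearing allylic terminus and loss of propan-2-ol (a 1,3-carbonyl transposition) is the established passage from dialkyl squarates to alkyl semisquarates.

Step 2
Reactants: 3 3-(propan-2-yloxy)cyclobut-3-ene-1,2-dione, 4 ethyl vinyl ether
Product: 6 racemic 4-(1-ethoxyethenyl)-4-hydroxy-3-(propan-2-yloxy)cyclobut-2-en-1-one, via 1-ethoxyvinyllithium 5 (not isolated)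
Conditions: t-BuLi, THF, −78 → 0 °C; then 3 in THF, −78 °C; sat. aq NH4Cl, −78 °C
Reagents that add atoms: none
Why: α-Lithiation of the vinyl ether followed by 1,2-addition of the organolithium to the ketone-like carbonyl beside the alkoxy-bearing carbon (the other carbonyl is deactivated as a vinylogous ester) is the standard organolithium addition to cyclobutenediones, low temperature disfavours conjugate addition, and the quaternary centre forms as a racemate.

Step 3
Reactants: 6 racemic 4-(1-ethoxyethenyl)-4-hydroxy-3-(propan-2-yloxy)cyclobut-2-en-1-one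
Product: 7 racemic 4-(1-ethoxyethenyl)-4-(methoxymethoxy)-3-(propan-2-yloxy)cyclobut-2-en-1-one
Conditions: MOMCl, iPr2NEt, Bu4NI (cat.), CH2Cl2, 0 °C → rt
Reagents that add atoms: chloromethyl methyl ether, COCCl
Why: O-alkylation of the tertiary alcohol by the highly reactive α-chloro ether under a hindered amine base (acetal protection) keeps the medium basic, so the acid-labile enol ether and the cyclobutenone should survive.

Step 4
Reactants: 7 racemic 4-(1-ethoxyethenyl)-4-(methoxymethoxy)-3-(propan-2-yloxy)cyclobut-2-en-1-one
Product: 10 3-ethoxy-4-(methoxymethoxy)-5-(propan-2-yloxy)phenol, via dienylketene 8 (not isolated), via cyclohexadienone 9 (not isolated)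
Conditions: toluene (degassed, dilute, base-washed glassware), 110 °C
Reagents that add atoms: none
Why: Heating should open the cyclobutenone by thermal conrotatory 4π electrocyclic cleavage of the C1–C4 bond to the (Z)-dienylketene 8, whose ketene carbon closes onto the terminal CH2 of the ethoxyvinyl group by thermal disrotatory 6π electrocyclisation (forming the B3–B4 bond and ring B as cyclohexadienone 9), and enolisation of 9 gives phenol 10. This is the Moore rearrangement of 4-alkenyl-4-alkoxycyclobutenones, a known benzannulation of squarate-derived cyclobutenones. Ring B is closed by a pericyclic 6π ring closure without any external reagent; no stereocentre is created and the single stereocentre of 7 is erased on aromatisation. The selectivity required is torquoselectivity in the ring opening: the oxygen donor on C4 (the OMOM group) rotates outward, which turns the ethoxyvinyl group inward, cis to the ketene, as closure demands. The atom mapping fixes the labels (ketene carbon → B4 with free OH, carbinol carbon → B1 with OMOM, semisquarate carbon → B6 with OiPr, vinyl ether carbon → B2 with OEt), so B2 never has to be told from B6 on a symmetric arene. Dilute, degassed, acid-free toluene should suppress ketene dimerisation, enol ether hydrolysis and oxidation of the electron-rich phenol.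

Step 5
Reactants: 10 3-ethoxy-4-(methoxymethoxy)-5-(propan-2-yloxy)phenol
Product: 11 1-ethoxy-5-methoxy-2-(methoxymethoxy)-3-(propan-2-yloxy)benzene
Conditions: MeI, K2CO3, acetone, 50 °C
Reagents that add atoms: iodomethane, CI
Why: Williamson etherification of the only free phenol (the unhindered B4–OH); the MOM acetal and the alkyl ethers are inert to carbonate base.

Step 6
Reactants: 11 1-ethoxy-5-methoxy-2-(methoxymethoxy)-3-(propan-2-yloxy)benzene
Product: 12 2-ethoxy-4-methoxy-6-(propan-2-yloxy)phenol
Conditions: HCl (cat.), MeOH, 40 °C, under argon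
Reagents that add atoms: none
Why: Acid-catalysed acetal exchange with methanol removes only the MOM group (as dimethoxymethane) and unveils B1–OH, since simple aryl alkyl ethers are stable to dilute acid.

Step 7
Reactants: 13 3,5-dimethoxyphenol
Product: 14 2-bromo-3,5-dimethoxyphenol
Conditions: NBS, iPr2NH (cat.), CH2Cl2, −78 → 0 °C
Reagents that add atoms: N-bromosuccinimide, O=C1CCC(=O)N1Br
Why: Amine-mediated ortho-selective electrophilic aromatic bromination should place bromine at C2, which is ortho to OH, ortho to one methoxy and para to the other, and any 4-bromo isomer would be removed by chromatography.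

Step 8
Reactants: 14 2-bromo-3,5-dimethoxyphenol
Product: 18 3,5-dimethoxy-2-(trimethylsilyl)phenyl trifluoromethanesulfonate, via silyl ether 15 (not isolated), via aryllithium 16 (not isolated), via lithium phenoxide 17 (not isolated)
Conditions: HMDS, THF, 65 °C, then evaporation; n-BuLi, THF, −100 °C; Tf2O, −100 °C → rt
Reagents that add atoms: hexamethyldisilazane, C[Si](C)(C)N[Si](C)(C)C; trifluoromethanesulfonic anhydride, O=S(=O)(OS(=O)(=O)C(F)(F)F)C(F)(F)F
Why: O-silylation, bromine–lithium exchange, anionic 1,3 O→C silyl migration (retro-Brook rearrangement) and triflation of the resulting phenoxide form the standard one-flask entry to ortho-silylaryl triflate aryne precursors.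

Step 9
Reactants: 12 2-ethoxy-4-methoxy-6-(propan-2-yloxy)phenol, 18 3,5-dimethoxy-2-(trimethylsilyl)phenyl trifluoromethanesulfonate
Product: 20 2-(3,5-dimethoxyphenoxy)-1-ethoxy-5-methoxy-3-(propan-2-yloxy)benzene, via aryne 19 (not isolated)
Conditions: CsF, MeCN, rt
Reagents that add atoms: none
Why: Fluoride-triggered 1,2-elimination gives 3,5-dimethoxybenzyne, and in this aryne O-arylation of a phenol the phenoxide of 12 should add at the aryne carbon remote from the flanking methoxy group (inductive stabilisation of the developing ortho anion), so protonation gives only the 3,5-dimethoxyphenyl ether, while the unhindered, very reactive electrophile tolerates the doubly ortho-substituted B1–OH.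

Step 10
Reactants: 20 2-(3,5-dimethoxyphenoxy)-1-ethoxy-5-methoxy-3-(propan-2-yloxy)benzene
Product: 21 2-(3,5-dimethoxyphenoxy)-3-ethoxy-5-methoxyphenol
Conditions: BCl3, CH2Cl2, −78 → 0 °C; then H2O
Reagents that add atoms: none
Why: In this Lewis-acid ether cleavage the secondary isopropyl group ionises far more readily than methyl or ethyl, so BCl3 at low temperature should remove it chemoselectively and free B6–OH.

Step 11
Reactants: 22 4-fluoro-3,5-dimethoxybenzaldehyde
Product: 23 2-bromo-4-fluoro-3,5-dimethoxybenzaldehyde
Conditions: NBS, MeCN, 40 °C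
Reagents that add atoms: N-bromosuccinimide, O=C1CCC(=O)N1Br
Why: Electrophilic aromatic bromination should occur at C2 (equivalent to C6), ortho to one methoxy and para to the other, as for 3,5-dimethoxy- and 3,4,5-trimethoxybenzaldehyde, and the monobromide is deactivated towards a second bromination.

Step 12
Reactants: 23 2-bromo-4-fluoro-3,5-dimethoxybenzaldehyde, 24 (2,4,6-trimethoxyphenyl)boronic acid
Product: 25 4-fluoro-3,5-dimethoxy-2-(2,4,6-trimethoxyphenyl)benzaldehyde
Conditions: Pd(OAc)2, SPhos, K3PO4, toluene/H2O, 100 °C (excess 24)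
Reagents that add atoms: none
Why: Suzuki–Miyaura coupling with a bulky electron-rich dialkylbiarylphosphine is suited to biaryls with four ortho substituents, excess boronic acid offsets protodeboronation, and the symmetric ring D means the hindered axis creates no stereoisomers.

Step 13
Reactants: 21 2-(3,5-dimethoxyphenoxy)-3-ethoxy-5-methoxyphenol, 25 4-fluoro-3,5-dimethoxy-2-(2,4,6-trimethoxyphenyl)benzaldehyde
Product: 26 4-[2-(3,5-dimethoxyphenoxy)-3-ethoxy-5-methoxyphenoxy]-3,5-dimethoxy-2-(2,4,6-trimethoxyphenyl)benzaldehyde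
Conditions: Cs2CO3, DMSO, 110 °C, under argon
Reagents that add atoms: none
Why: Nucleophilic aromatic substitution (SNAr) of fluoride by the B6 phenoxide is activated by the para formyl group, which stabilises the Meisenheimer adduct, with fluoride as the best leaving group for addition–elimination.

Step 14
Reactants: 26 4-[2-(3,5-dimethoxyphenoxy)-3-ethoxy-5-methoxyphenoxy]-3,5-dimethoxy-2-(2,4,6-trimethoxyphenyl)benzaldehyde
Product: 28 4-[2-(3,5-dimethoxyphenoxy)-3-ethoxy-5-methoxyphenoxy]-3,5-dimethoxy-2-(2,4,6-trimethoxyphenyl)phenol, via aryl formate 27 (not isolated)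
Conditions: mCPBA, CH2Cl2, 0 °C → rt; then K2CO3 (cat.), MeOH, rt
Reagents that add atoms: meta-chloroperoxybenzoic acid, OOC(=O)c1cccc(Cl)c1
Why: In this Baeyer–Villiger (Dakin-type) oxidation the electron-rich, ortho-substituted aryl group should migrate in preference to hydrogen to give formate 27, and methanolysis releases the C4 phenol.

Step 15
Reactants: 28 4-[2-(3,5-dimethoxyphenoxy)-3-ethoxy-5-methoxyphenoxy]-3,5-dimethoxy-2-(2,4,6-trimethoxyphenyl)phenol
Product: 29 3-[2-(3,5-dihydroxyphenoxy)-3,5-dihydroxyphenoxy]biphenyl-2,2',4,4',6,6'-hexol (CNP0210555.0)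
Conditions: BBr3 (large excess), CH2Cl2, −78 °C → rt; then MeOH, H2O, under argon
Reagents that add atoms: none
Why: Lewis-acid ether cleavage by BBr3 removes the eight methyl groups and the ethyl group through bromide attack on the O-alkyl carbons, whereas the diaryl ether and biaryl bonds offer no sp3 carbon for substitution and should persist.

**Compound list**

1 | diisopropyl squarate (3,4-di(propan-2-yloxy)cyclobut-3-ene-1,2-dione) | CC(C)OC1=C(OC(C)C)C(=O)C1=O | starting material
2 | racemic 4-hydroxy-2,3-di(propan-2-yloxy)cyclobut-2-en-1-one | CC(C)OC1=C(OC(C)C)C(O)C1=O | intermediate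
3 | 3-(propan-2-yloxy)cyclobut-3-ene-1,2-dione | CC(C)OC1=CC(=O)C1=O | intermediate
4 | ethyl vinyl ether | C=COCC | starting material
5 | 1-ethoxyvinyllithium | [Li]C(=C)OCC | intermediate
6 | racemic 4-(1-ethoxyethenyl)-4-hydroxy-3-(propan-2-yloxy)cyclobut-2-en-1-one | CCOC(=C)C1(O)C(OC(C)C)=CC1=O | intermediate
7 | racemic 4-(1-ethoxyethenyl)-4-(methoxymethoxy)-3-(propan-2-yloxy)cyclobut-2-en-1-one | CCOC(=C)C1(OCOC)C(OC(C)C)=CC1=O | intermediate
8 | (3Z)-5-ethoxy-4-(methoxymethoxy)-3-(propan-2-yloxy)hexa-1,3,5-trien-1-one | O=C=C/C(OC(C)C)=C(/OCOC)C(OCC)=C | intermediate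
9 | 5-ethoxy-4-(methoxymethoxy)-3-(propan-2-yloxy)cyclohexa-2,4-dien-1-one | O=C1C=C(OC(C)C)C(OCOC)=C(OCC)C1 | intermediate
10 | 3-ethoxy-4-(methoxymethoxy)-5-(propan-2-yloxy)phenol | CCOc1cc(O)cc(OC(C)C)c1OCOC | intermediate
11 | 1-ethoxy-5-methoxy-2-(methoxymethoxy)-3-(propan-2-yloxy)benzene | CCOc1cc(OC)cc(OC(C)C)c1OCOC | intermediate
12 | 2-ethoxy-4-methoxy-6-(propan-2-yloxy)phenol | CCOc1cc(OC)cc(OC(C)C)c1O | intermediate
13 | 3,5-dimethoxyphenol | COc1cc(O)cc(OC)c1 | starting material
14 | 2-bromo-3,5-dimethoxyphenol | COc1cc(O)c(Br)c(OC)c1 | intermediate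
15 | (2-bromo-3,5-dimethoxyphenoxy)trimethylsilane | COc1cc(O[Si](C)(C)C)c(Br)c(OC)c1 | intermediate
16 | [2,4-dimethoxy-6-(trimethylsilyloxy)phenyl]lithium | [Li]c1c(OC)cc(OC)cc1O[Si](C)(C)C | intermediate
17 | lithium 3,5-dimethoxy-2-(trimethylsilyl)phenoxide | [Li+].[O-]c1cc(OC)cc(OC)c1[Si](C)(C)C | intermediate
18 | 3,5-dimethoxy-2-(trimethylsilyl)phenyl trifluoromethanesulfonate | COc1cc(OC)c([Si](C)(C)C)c(OS(=O)(=O)C(F)(F)F)c1 | intermediate
19 | 3,5-dimethoxybenzyne (1,2-didehydro-3,5-dimethoxybenzene) | COC1=CC(OC)=CC#C1 | intermediate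
20 | 2-(3,5-dimethoxyphenoxy)-1-ethoxy-5-methoxy-3-(propan-2-yloxy)benzene | CCOc1cc(OC)cc(OC(C)C)c1Oc1cc(OC)cc(OC)c1 | intermediate
21 | 2-(3,5-dimethoxyphenoxy)-3-ethoxy-5-methoxyphenol | CCOc1cc(OC)cc(O)c1Oc1cc(OC)cc(OC)c1 | intermediate
22 | 4-fluoro-3,5-dimethoxybenzaldehyde | COc1cc(C=O)cc(OC)c1F | starting material
23 | 2-bromo-4-fluoro-3,5-dimethoxybenzaldehyde | COc1cc(C=O)c(Br)c(OC)c1F | intermediate
24 | (2,4,6-trimethoxyphenyl)boronic acid | COc1cc(OC)c(B(O)O)c(OC)c1 | starting material
25 | 4-fluoro-3,5-dimethoxy-2-(2,4,6-trimethoxyphenyl)benzaldehyde | COc1cc(C=O)c(-c2c(OC)cc(OC)cc2OC)c(OC)c1F | intermediate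
26 | 4-[2-(3,5-dimethoxyphenoxy)-3-ethoxy-5-methoxyphenoxy]-3,5-dimethoxy-2-(2,4,6-trimethoxyphenyl)benzaldehyde | CCOc1cc(OC)cc(Oc2c(OC)cc(C=O)c(-c3c(OC)cc(OC)cc3OC)c2OC)c1Oc1cc(OC)cc(OC)c1 | intermediate
27 | 4-[2-(3,5-dimethoxyphenoxy)-3-ethoxy-5-methoxyphenoxy]-3,5-dimethoxy-2-(2,4,6-trimethoxyphenyl)phenyl formate | CCOc1cc(OC)cc(Oc2c(OC)cc(OC=O)c(-c3c(OC)cc(OC)cc3OC)c2OC)c1Oc1cc(OC)cc(OC)c1 | intermediate
28 | 4-[2-(3,5-dimethoxyphenoxy)-3-ethoxy-5-methoxyphenoxy]-3,5-dimethoxy-2-(2,4,6-trimethoxyphenyl)phenol | CCOc1cc(OC)cc(Oc2c(OC)cc(O)c(-c3c(OC)cc(OC)cc3OC)c2OC)c1Oc1cc(OC)cc(OC)c1 | intermediate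
29 | 3-[2-(3,5-dihydroxyphenoxy)-3,5-dihydroxyphenoxy]biphenyl-2,2',4,4',6,6'-hexol | Oc1cc(O)cc(Oc2c(O)cc(O)cc2Oc2c(O)cc(O)c(-c3c(O)cc(O)cc3O)c2O)c1 | target

**Step count**

Total: 15 steps. Longest linear sequence: 11 steps (steps 1–6, 9, 10, 13, 14, 15, from diisopropyl squarate).

**Steps most likely to fail**

Step 13 (SNAr). The fluoride lies between two methoxy groups and the phenoxide of 21 carries an ortho aryloxy group. Formation of the Meisenheimer adduct may therefore be so slow that oxidative decomposition of the electron-rich phenoxide or base-induced degradation of the aldehyde takes over. The fallback sets out from 21 and returns at 26, replacing addition–elimination by a copper-catalysed Ullmann etherification of an aryl bromide. Commercial 4-bromo-3,5-dimethoxybenzaldehyde would be iodinated ortho to the formyl group (NIS, TFA, MeCN) to 4-bromo-2-iodo-3,5-dimethoxybenzaldehyde F1. F1 would be coupled at the more reactive C–I bond with boronic acid 24 (Pd(PPh3)4, Ba(OH)2, DME/H2O, 80 °C) to 4-bromo-3,5-dimethoxy-2-(2,4,6-trimethoxyphenyl)benzaldehyde F2. F2 would then be joined to 21 with CuI, picolinic acid and K3PO4 in DMSO at 100 °C to give 26, after which steps 14 and 15 follow unchanged.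

Step 12 (Suzuki–Miyaura coupling). Transmetalation onto a palladium centre flanked by formyl and methoxy groups may be slower than base-promoted protodeboronation of the 2,6-dimethoxy-substituted boronic acid, which would consume 24 without forming the biaryl bond. The fallback sets out from 23 and returns at 25, using a Negishi coupling with an organozinc made by C–H lithiation, which has no protodemetalation pathway under anhydrous conditions. Commercial 1,3,5-trimethoxybenzene with n-BuLi (THF, 0 °C) should give (2,4,6-trimethoxyphenyl)lithium F3, and ZnCl2 converts it into chloro(2,4,6-trimethoxyphenyl)zinc F4. F4 is then coupled with 23 using Pd2(dba)3 and RuPhos in THF at 60 °C; the arylzinc chloride is not expected to add to the aldehyde at this temperature.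

Step 15 (global dealkylation). Nine ethers must fall in one operation. The ethyl ether and the methyl ethers around the biaryl axis may lag behind, acid formed on partial hydrolysis may brominate the phloroglucinol-type rings, and the free decaphenol may oxidise during chromatography. The fallback sets out from 28 and returns at 29, using capture and release through the peracetate. The crude product of the BBr3 treatment would be acetylated without purification (Ac2O, pyridine, DMAP) to the decaacetate of 29 F5. F5 is stable to air and silica and can be separated from under-cleaved material, which is resubmitted. F5 is then deacetylated by acid methanolysis (AcCl in MeOH, rt, under argon) to 29.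

**Further compounds**

F1 | step 13 | 4-bromo-2-iodo-3,5-dimethoxybenzaldehyde | COc1cc(C=O)c(I)c(OC)c1Br
F2 | step 13 | 4-bromo-3,5-dimethoxy-2-(2,4,6-trimethoxyphenyl)benzaldehyde | COc1cc(C=O)c(-c2c(OC)cc(OC)cc2OC)c(OC)c1Br
F3 | step 12 | (2,4,6-trimethoxyphenyl)lithium | [Li]c1c(OC)cc(OC)cc1OC
F4 | step 12 | chloro(2,4,6-trimethoxyphenyl)zinc | Cl[Zn]c1c(OC)cc(OC)cc1OC
F5 | step 15 | decaacetate of 29 (all ten phenolic hydroxyls acetylated) | CC(=O)Oc1cc(OC(C)=O)cc(Oc2c(OC(C)=O)cc(OC(C)=O)cc2Oc2c(OC(C)=O)cc(OC(C)=O)c(-c3c(OC(C)=O)cc(OC(C)=O)cc3OC(C)=O)c2OC(C)=O)c1
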